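Remark: guaiane numbering is used for the target (C1–C5 cyclopentenone, C1/C5–C10 seven-membered ring, C11 the carbinol carbon, C14 the methyl on C10, C15 the methyl on C4). The SMILES is read as (1R,7S,8R,10S), with H-1, the C10 methyl, the C8 oxygen and the C7 side chain all on one face of the seven-membered ring.

## The problem

The target is a guaiane: a 2-methylcyclopentenone (C3=O, C4=C5) fused through C1–C5 to a cycloheptane. All four stereocentres (C1, C10, C7, C8) sit on the flexible seven-membered ring. They form two adjacent pairs (C1/C10 and C7/C8) separated by C9 on one side and C5–C6 on the other, so neither pair reliably controls the other. C1 is γ to the enone and can be left to equilibration, but C7, C8 and C10 must be set kinetically and in one absolute sense. The two esters differ: a secondary isobutyrate at C8 and a tertiary acetate at C11, cis and 1,3 to each other, so late acylation of a tertiary alcohol risks acyl migration and elimination. A cycloheptanone precursor with its carbonyl at C5 has CH2 groups on both sides (C1 and C6), so cyclopentenone annulation has no built-in regiocontrol. The feature that the plan exploits is this: C6 is the γ-carbon of the enone and C11 is joined to it through C7, so C11–OAc plus C6–H is the retron of an acid addition across a C6–C7–C11 cyclopropane. With the C6–C11 bond closed and C5 and C8 both written as ketones, the seven-membered ring has a mirror plane through C10 and C11. The target therefore hides a meso diketone (5), whose desymmetrization is the key step.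

## Retrosynthesis

12 ⇒ 11. The C11–O bond of the acetate and the C6–H bond are removed together by closing C6–C11. This is preferred to cutting the acetate as an ester, because the tertiary acetate then comes from acetate capture of a tertiary cation and never needs acylation. The precursor 11 has one ester instead of two, and its cyclopropane fixes C7. The forward step must open only the cyclopropane bond that is aligned with the enone and leads to the tertiary carbon.

11 ⇒ 10 ⇒ 8 (through 9). The isobutyrate is cut at the ester C–O bond, which gives alcohol 10. The cyclopentenone is cut at C4=C5 (aldol condensation) and at the C3 carbonyl (hydration of an alkyne), which leads back to butynyl ketone 8. An aldol closure is chosen over a Pauson–Khand or metathesis closure because the ketone at C5 is already present in 8. The cyclopropane at C6 cannot enolize, so only one closure is possible. Forward, hydration must place the oxygen on C3.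

8 ⇒ 6. The C1–C2 bond is cut as an enolate alkylation. In 6 the cyclopropane blocks enolization toward C6, which solves the C1/C6 regiochemistry problem of a plain cycloheptanone. The bridge and the C10 methyl both direct the electrophile to the face that gives the H-1 configuration of the target.

6 ⇒ 5 (key). The C8–H bond is removed to give meso diketone 5. This is preferred to any chiral-pool or auxiliary construction because one reduction of an achiral compound fixes the absolute configuration at C7, C8 and C10 and also decides which carbonyl becomes the C8 oxygen and which the C5 annulation site. The forward reaction must choose one of two enantiotopic carbonyls, choose its face, and stop after one reduction.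

5 ⇒ 4. The C6–C11 and C7–C11 bonds are cut as an isopropylidene transfer to enedione 4. The cis ring fusion is compulsory, and the only open question is the face relative to the remote methyl. 4 is achiral and has no stereocentre.

4 ⇒ 3 ⇒ 1. The C6=C7 bond is cut as an intramolecular coupling of two diazo carbons in 3, and the C5–C6 and C7–C8 bonds as acylations of a one-carbon diazo reagent by the diacid chloride 2 of 1. 3-Methylglutaric acid 1 supplies C5, C1, C10, C14, C9 and C8 in the correct symmetric arrangement, and the whole ring is built in two directions at once.

## Roads not taken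

Alternative 1: the obvious cut. Both acyl groups go on last, the cyclopentenone comes from alkylation and aldol condensation on cycloheptanone A1, and the seven-membered ring comes from ring-closing metathesis of an acyclic diene assembled by an auxiliary-controlled aldol reaction on a chiral-pool aldehyde. The forward key step would be the metathesis followed by the annulation. The chosen plan is better on three counts. A1 has enolizable CH2 groups at both C1 and C6, so the annulation regiochemistry is not controlled. C7/C8, C10 and C1 would each be set by a separate device (auxiliary, chiral pool, equilibration). The tertiary C11 hydroxyl would have to be acetylated at the end next to the C8 ester, and the route would be about twice as long.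

Alternative 2: both rings in one step by a rhodium-catalysed allenic Pauson–Khand reaction of allene-yne A2, which gives dienone A3 with C3=O, C4=C5 and C1=C10 in place. The cut is attractive, but A3 must then take up hydrogen at C1 and C10 from opposite faces (H-1 on the face of the C10 methyl), which no hydrogenation delivers. The 1,6-reduction and protonation would be governed only by the distant C7/C8 centres. A2 also still needs an aldol and an allene synthesis. The chosen plan sets C10 before the five-membered ring exists and sets C1 under the control of two neighbouring groups.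

Alternative 3: semisynthesis from the commercial guaiane (−)-guaiol A4, which already has the skeleton, the C11 hydroxyl and the correct C7 and C10 configurations. The forward key step would be hydroxylation of the unactivated C8 methylene (by a P450 monooxygenase or a C11-OH-directed C–H functionalization). This would be followed by oxidation at C3 and a shift of the C1=C5 alkene to C4=C5. C6 and C8 are both γ to the C11 oxygen and C6 is also allylic, so nothing in A4 marks C8 for attack, and three further redox operations on unactivated positions would follow. The chosen plan uses an enzyme class (carbonyl reduction) for which group and face selectivity on cyclic diketones is established.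

Key step: step 4

## Route

Step 1
Reactants: 1 3-methylpentanedioic acid (3-methylglutaric acid)
Product: 3 1,7-bis(diazo)-4-methylheptane-2,6-dione, via 3-methylpentanedioyl dichloride 2 (not isolated)
Conditions: SOCl2 (3 equiv), DMF (cat.), 70 °C, then evaporate; CH2N2 (5 equiv), Et2O, 0 °C
Reagents that add atoms: diazomethane, C=[N+]=[N-]; thionyl chloride, O=S(Cl)Cl (chlorine, in 2 only)
Why: Acyl chloride formation, then acylation of diazomethane (first stage of the Arndt–Eistert sequence); excess diazomethane removes HCl as chloromethane so that no chloromethyl ketone forms. No stereocentre is present, since C4 carries two identical arms.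

Step 2
Reactants: 3 1,7-bis(diazo)-4-methylheptane-2,6-dione
Product: 4 6-methylcyclohept-2-ene-1,4-dione
Conditions: Cu(acac)2 (5 mol%), benzene, reflux, slow addition of 3 (high dilution)
Reagents that add atoms: none
Why: Copper-catalysed loss of N2 gives a keto carbenoid that is attacked by the nucleophilic carbon of the second diazo ketone, and loss of the second N2 leaves the C=C bond (intramolecular carbene dimerisation of bis-diazo ketones, a known entry to cyclic cis-enediones). The ring allows only the cis alkene, and 4 is achiral.

Step 3
Reactants: 4 6-methylcyclohept-2-ene-1,4-dione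
Product: 5 meso-(1R,4r,7S)-4,8,8-trimethylbicyclo[5.1.0]octane-2,6-dione (4-methyl cis to the C8 bridge)
Conditions: iPr(Ph)2S+ BF4− (1.1 equiv), LiN(iPr)2 (1.1 equiv), DME, −78 °C; then 4, −78 → −30 °C
Reagents that add atoms: isopropyldiphenylsulfonium tetrafluoroborate, CC(C)[S+](c1ccccc1)c1ccccc1.F[B-](F)(F)F
Why: Corey–Chaykovsky-type cyclopropanation with diphenylsulfonium isopropylide: conjugate addition to the doubly activated alkene, then 3-exo-tet closure with loss of Ph2S; the ring fusion can only be cis. The ylide should attack the face away from the out-of-plane C6 of 4, whose methyl group is pseudo-equatorial, which places the methyl group cis to the new bridge; the minor trans meso isomer is removed by chromatography.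

Step 4
Reactants: 5 meso-(1R,4r,7S)-4,8,8-trimethylbicyclo[5.1.0]octane-2,6-dione
Product: 6 (1S,4S,6R,7R)-6-hydroxy-4,8,8-trimethylbicyclo[5.1.0]octan-2-one
Conditions: ketoreductase (NADPH-dependent, chosen from a screening panel), NADP+ (cat.), propan-2-ol (10% v/v), phosphate buffer pH 7.0, 30 °C
Reagents that add atoms: none
Why: The ketoreductase binds 5 so that only one of the two enantiotopic carbonyl groups (the one next to the R-configured bridgehead) lies over the nicotinamide ring, and NADPH transfers hydride to it while propan-2-ol regenerates the cofactor. The closest known reaction type is the ketoreductase or yeast monoreduction of meso and prochiral cyclic diketones. No ring is closed. The one new stereocentre, C6 of 6 (C8 of the target), is set R by the enzyme, and the substrate helps, because the endo methyl group of the dimethylcyclopropane blocks the syn face, so hydride arrives anti and the hydroxyl group ends up cis to the bridge. Choosing one carbonyl also fixes the absolute configuration of both bridgeheads and of the methyl-bearing carbon, which were only relative before. The step needs enantiotopic-group selectivity, face selectivity and a stop after one reduction. The first two come from the chiral pocket, which tells the bulky cyclopropyl flank from the CH2 flank; the third comes from the remaining carbonyl of 6 being the mirror-image, mismatched one and partly masked as a bridged hemiketal.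

Step 5
Reactants: 6 (1S,4S,6R,7R)-6-hydroxy-4,8,8-trimethylbicyclo[5.1.0]octan-2-one
Product: 8 (1S,3R,4S,6R,7R)-3-(but-2-yn-1-yl)-6-hydroxy-4,8,8-trimethylbicyclo[5.1.0]octan-2-one, via dilithium enolate-alkoxide 7 (not isolated)
Conditions: LiN(iPr)2 (2.2 equiv), THF, −78 → −20 °C; 1-bromobut-2-yne (1.1 equiv), DMPU, −78 → 0 °C
Reagents that add atoms: 1-bromobut-2-yne, CC#CCBr
Why: Kinetic enolate alkylation; the ketone can enolize only toward C3 because the other α-carbon is a cyclopropane carbon, and the lithium alkoxide is a much poorer nucleophile than the enolate. The new stereocentre C3 (C1 of the target) is set by attack anti to both the adjacent C4 methyl group and the dimethylcyclopropane bridge, which gives the trans relationship required.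

Step 6
Reactants: 8 (1S,3R,4S,6R,7R)-3-(but-2-yn-1-yl)-6-hydroxy-4,8,8-trimethylbicyclo[5.1.0]octan-2-one
Product: 10 (1aR,2R,4S,4aR,7bS)-2-hydroxy-1,1,4,7-tetramethyl-1,1a,2,3,4,4a,5,7b-octahydro-6H-cyclopropa[e]azulen-6-one, via 1,4-diketone 9 (not isolated)
Conditions: NaAuCl4·2H2O (2 mol%), MeOH/H2O (10:1), rt; then KOH (1 equiv), 60 °C
Reagents that add atoms: water, O (carbonyl oxygen of 9)
Why: Gold activates the alkyne and the ring carbonyl oxygen adds 5-exo-dig to the nearer alkyne carbon, so hydration places the new carbonyl only there and gives 1,4-diketone 9 (carbonyl-assisted alkyne hydration). KOH then effects the intramolecular aldol condensation, in which only the ethyl-ketone CH2 can close a five-membered ring onto the ring carbonyl, and dehydration gives the tetrasubstituted enone. No new stereocentre forms, and the carbon next to the methyl-bearing centre keeps the trans arrangement, which is also the expected thermodynamic one.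

Step 7
Reactants: 10 (1aR,2R,4S,4aR,7bS)-2-hydroxy-1,1,4,7-tetramethyl-1,1a,2,3,4,4a,5,7b-octahydro-6H-cyclopropa[e]azulen-6-one
Product: 11 (1aR,2R,4S,4aR,7bS)-1,1,4,7-tetramethyl-6-oxo-1a,2,3,4,4a,5,6,7b-octahydro-1H-cyclopropa[e]azulen-2-yl 2-methylpropanoate
Conditions: iPrCOCl (1.5 equiv), pyridine, DMAP (cat.), CH2Cl2, 0 °C → rt
Reagents that add atoms: 2-methylpropanoyl chloride, CC(C)C(=O)Cl
Why: DMAP-catalysed acylation of the only hydroxyl group in the molecule; the conditions are too mild to enolize the enone, so no stereocentre is affected.

Step 8
Reactants: 11 (1aR,2R,4S,4aR,7bS)-1,1,4,7-tetramethyl-6-oxo-1a,2,3,4,4a,5,6,7b-octahydro-1H-cyclopropa[e]azulen-2-yl 2-methylpropanoate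
Product: 12 (5S,6R,8S,8aR)-5-(2-acetoxypropan-2-yl)-3,8-dimethyl-2-oxo-1,2,4,5,6,7,8,8a-octahydroazulen-6-yl 2-methylpropanoate (target)
Conditions: AcOH (solvent), H2SO4 (5 mol%), 20 °C
Reagents that add atoms: acetic acid, CC(=O)O
Why: Protonation of the enone oxygen makes the enone β-carbon a cyclopropylcarbinyl cation; the external cyclopropane bond to the CMe2 carbon, which is aligned with the π system and leads to a tertiary cation, breaks, acetic acid captures that carbon, and the dienol returns to the conjugated enone with C6 as CH2 (homoconjugate addition of a carboxylic acid to a cyclopropyl ketone, here through the enone, as in the acetolysis of 3,5-cyclosteroid 6-ketones). No stereocentre is touched: C7 keeps its configuration and the former bridgehead C6 becomes CH2.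

## Compound list

1 | 3-methylpentanedioic acid (3-methylglutaric acid) | CC(CC(=O)O)CC(=O)O | starting material
2 | 3-methylpentanedioyl dichloride | CC(CC(=O)Cl)CC(=O)Cl | intermediate
3 | 1,7-bis(diazo)-4-methylheptane-2,6-dione | CC(CC(=O)C=[N+]=[N-])CC(=O)C=[N+]=[N-] | intermediate
4 | 6-methylcyclohept-2-ene-1,4-dione | CC1CC(=O)C=CC(=O)C1 | intermediate
5 | meso-(1R,4r,7S)-4,8,8-trimethylbicyclo[5.1.0]octane-2,6-dione (4-methyl cis to the C8 bridge) | CC1(C)[C@H]2[C@@H]1C(=O)C[C@@H](C)CC2=O | intermediate
6 | (1S,4S,6R,7R)-6-hydroxy-4,8,8-trimethylbicyclo[5.1.0]octan-2-one | CC1(C)[C@H]2[C@@H]1C(=O)C[C@@H](C)C[C@H]2O | intermediate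
7 | dilithium (1S,4S,6R,7R)-4,8,8-trimethylbicyclo[5.1.0]oct-2-ene-2,6-bis(olate) | CC1(C)[C@H]2[C@@H]1C([O-])=C[C@@H](C)C[C@H]2[O-].[Li+].[Li+] | intermediate
8 | (1S,3R,4S,6R,7R)-3-(but-2-yn-1-yl)-6-hydroxy-4,8,8-trimethylbicyclo[5.1.0]octan-2-one | CC1(C)[C@H]2[C@@H]1C(=O)[C@H](CC#CC)[C@@H](C)C[C@H]2O | intermediate
9 | (1S,3R,4S,6R,7R)-6-hydroxy-4,8,8-trimethyl-3-(2-oxobutyl)bicyclo[5.1.0]octan-2-one | CC1(C)[C@H]2[C@@H]1C(=O)[C@H](CC(=O)CC)[C@@H](C)C[C@H]2O | intermediate
10 | (1aR,2R,4S,4aR,7bS)-2-hydroxy-1,1,4,7-tetramethyl-1,1a,2,3,4,4a,5,7b-octahydro-6H-cyclopropa[e]azulen-6-one | CC1(C)[C@H]2[C@@H]1C3=C(C)C(=O)C[C@@H]3[C@@H](C)C[C@H]2O | intermediate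
11 | (1aR,2R,4S,4aR,7bS)-1,1,4,7-tetramethyl-6-oxo-1a,2,3,4,4a,5,6,7b-octahydro-1H-cyclopropa[e]azulen-2-yl 2-methylpropanoate | CC1(C)[C@H]2[C@@H]1C3=C(C)C(=O)C[C@@H]3[C@@H](C)C[C@H]2OC(=O)C(C)C | intermediate
12 | (5S,6R,8S,8aR)-5-(2-acetoxypropan-2-yl)-3,8-dimethyl-2-oxo-1,2,4,5,6,7,8,8a-octahydroazulen-6-yl 2-methylpropanoate | CC(=O)OC(C)(C)[C@H]1CC2=C(C)C(=O)C[C@@H]2[C@@H](C)C[C@H]1OC(=O)C(C)C | target

## Step count and risks

Total: 8 steps. Longest linear sequence: 8 steps from 1 (the route is fully linear).

Step 4 (key). No enzyme of the panel may combine discrimination between the two enantiotopic carbonyl groups with delivery of hydride anti to the bridge, or reduction may run on to the diol. The fallback sets out from 5: NaBH4 at low temperature, relying on the substrate's own facial bias, should give the racemic cis-hydroxy ketone F1. Kinetic resolution by lipase-catalysed acylation (Candida antarctica lipase B, vinyl acetate) should acylate the 6R enantiomer to acetate F2. After separation from the unreacted enantiomer, methanolysis (K2CO3, MeOH) returns to the route at 6.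

Step 2. Coupling between molecules (oligomers) and other carbenoid pathways may outrun closure of the seven-membered ring. The fallback sets out from 1 (through 2): amidation with MeNHOMe·HCl and pyridine gives bis-Weinreb amide F3, and vinylmagnesium bromide gives divinyl diketone F4. Ring-closing metathesis with the second-generation Hoveyda–Grubbs catalyst in hot toluene then forms the C=C bond and comes back at 4.

Step 3. Facial selectivity relative to the remote methyl group may be poor, and the basic ylide may enolize 4 instead of adding to it. The fallback sets out from 4 and accepts the mixture of 5 and its methyl epimer F5. Dehydrogenation of the mixture with IBX gives the single racemic enone F6, and conjugate reduction with [(Ph3P)CuH]6, which should deliver hydride anti to the bridge, comes back at 5 as the cis isomer only.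

Step 8. The C11 cation may lose a proton to give the isopropenyl group instead of taking up acetate. The neighbouring C8 ester carbonyl may capture the cation and cause acyl migration. Ionization of the cyclopropylcarbinyl ester may open the other cyclopropane bond. The fallback sets out from 11: opening in dilute aqueous HClO4/THF, where water is the nucleophile and any ester participation hydrolyses to the same product, gives tertiary alcohol F7. Acetylation of the tertiary hydroxyl (Ac2O, Sc(OTf)3 cat., MeCN, −20 °C) comes back at 12.

Step 5. The lithium alkoxide may add to the ketone (bridged hemiketal) and slow enolization, and O-alkylation or double alkylation may compete. The fallback sets out from 6: silylation (TBSCl, imidazole) gives silyl ether F8, alkylation with one equivalent of LiN(iPr)2 and 1-bromobut-2-yne gives F9, the conditions of step 6 give silyl enone F10, and Bu4NF comes back at 10.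

## Further compounds

F1 | step 4 | rac-(1S,4S,6R,7R)-6-hydroxy-4,8,8-trimethylbicyclo[5.1.0]octan-2-one (racemate, one enantiomer drawn) | CC1(C)[C@H]2[C@@H]1C(=O)C[C@@H](C)C[C@H]2O
F2 | step 4 | (1R,2R,4S,7S)-4,8,8-trimethyl-6-oxobicyclo[5.1.0]octan-2-yl acetate | CC1(C)[C@H]2[C@@H]1C(=O)C[C@@H](C)C[C@H]2OC(C)=O
F3 | step 2 | N1,N5-dimethoxy-N1,N5,3-trimethylpentanediamide | CC(CC(=O)N(C)OC)CC(=O)N(C)OC
F4 | step 2 | 5-methylnona-1,8-diene-3,7-dione | CC(CC(=O)C=C)CC(=O)C=C
F5 | step 3 | meso-(1R,4s,7S)-4,8,8-trimethylbicyclo[5.1.0]octane-2,6-dione (4-methyl trans to the C8 bridge) | CC1(C)[C@H]2[C@@H]1C(=O)C[C@H](C)CC2=O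
F6 | step 3 | rac-(1S,7R)-4,8,8-trimethylbicyclo[5.1.0]oct-3-ene-2,6-dione (racemate, one enantiomer drawn) | CC1(C)[C@H]2[C@@H]1C(=O)C=C(C)CC2=O
F7 | step 8 | (5S,6R,8S,8aR)-5-(2-hydroxypropan-2-yl)-3,8-dimethyl-2-oxo-1,2,4,5,6,7,8,8a-octahydroazulen-6-yl 2-methylpropanoate | CC(C)(O)[C@H]1CC2=C(C)C(=O)C[C@@H]2[C@@H](C)C[C@H]1OC(=O)C(C)C
F8 | step 5 | (1S,4S,6R,7R)-6-[(tert-butyldimethylsilyl)oxy]-4,8,8-trimethylbicyclo[5.1.0]octan-2-one | CC1(C)[C@H]2[C@@H]1C(=O)C[C@@H](C)C[C@H]2O[Si](C)(C)C(C)(C)C
F9 | step 5 | (1S,3R,4S,6R,7R)-3-(but-2-yn-1-yl)-6-[(tert-butyldimethylsilyl)oxy]-4,8,8-trimethylbicyclo[5.1.0]octan-2-one | CC1(C)[C@H]2[C@@H]1C(=O)[C@H](CC#CC)[C@@H](C)C[C@H]2O[Si](C)(C)C(C)(C)C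
F10 | step 5 | (1aR,2R,4S,4aR,7bS)-2-[(tert-butyldimethylsilyl)oxy]-1,1,4,7-tetramethyl-1,1a,2,3,4,4a,5,7b-octahydro-6H-cyclopropa[e]azulen-6-one | CC1(C)[C@H]2[C@@H]1C3=C(C)C(=O)C[C@@H]3[C@@H](C)C[C@H]2O[Si](C)(C)C(C)(C)C
A1 | alternative 1 | (3S,4R,6S)-4-hydroxy-3-(2-hydroxypropan-2-yl)-6-methylcycloheptan-1-one | CC(C)(O)[C@H]1CC(=O)C[C@@H](C)C[C@H]1O
A2 | alternative 2 | (3S,4R)-3-(but-2-yn-1-yl)-2,6-dimethylocta-6,7-diene-2,4-diol | CC#CC[C@H](C(C)(C)O)[C@H](O)CC(C)=C=C
A3 | alternative 2 | (5S,6R)-6-hydroxy-5-(2-hydroxypropan-2-yl)-3,8-dimethyl-4,5,6,7-tetrahydroazulen-2(1H)-one | CC1=C2C[C@H](C(C)(C)O)[C@H](O)CC(C)=C2CC1=O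
A4 | alternative 3 | (−)-guaiol, 2-[(3S,5R,8S)-3,8-dimethyl-1,2,3,4,5,6,7,8-octahydroazulen-5-yl]propan-2-ol | C[C@H]1CCC2=C1C[C@H](C(C)(C)O)CC[C@@H]2C
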